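Readings and results come from a simulation on assumed constants; the scatter is artificial.

**Nearest neighbour.** The theta run is the close neighbour of Thursday's flask: it has the same substrate charge, 0.012 M, but activator at 1.4 equiv against 0.950 equiv. Its ring reads 9.1% of the charge at 4.00 min, a reading good to 0.3 percentage points, and its late slope is about half of that early one.

| flask | substrate | activator | remark | time |
|---|---|---|---|---|
| theta | 0.012 M | 1.4 equiv | run made earlier |  |
| Thursday's | 0.012 M | 0.950 equiv |  | 1.0 h |
| Wednesday's | 0.025 M | 0.950 equiv |  | 1.0 h |
| Monday's | 0.050 M | 0.950 equiv |  | 1.0 h |
| Sunday's | 0.10 M | 0.950 equiv |  | 1.0 h |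
| Friday's | 0.20 M | 0.950 equiv |  | 1.0 h |

theta run (percent of the substrate charged)

| time / min | ring / % |
|---|---|
| 2.00 | 4.4 |
| 4.00 | 9.1 |
| 6.00 | 13.1 |
| 8.00 | 15.3 |
| 10.0 | 18.2 |
| 12.0 | 20.5 |

(readings scatter by 0.3 percentage points)

- "hardly changes" means that all values lie within two and a half points (for a concentration: within two and a half percent of the largest)

1. [ring] at the end for Thursday's, Wednesday's, Monday's, Sunday's, Friday's, in this order
2. how that number moves from the first to the last of them (rises, then falls / hardly changes / rises all the way / falls all the way / falls, then rises)

**The clock.** Dividing that time by that fraction gives 44.0 min. I call this the charge clock, the time in which the start slope of ring would take up the whole charge. The theta run stops at 12.0 min, shorter than its clock, so it ends low, at 20.5%. I take the slope to follow the activator concentration, so in logarithms Thursday's clock gains 0.168 and comes to 64.8 min. That is longer than Thursday's time of 1.0 h, so Thursday's flask also ends inside its first clock, but with a time that the theta run never had.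

**Up the row.** Friday's charge takes 1.22 off the logarithm of Thursday's clock, which leaves 3.89 min, shorter than the hour. I expect Friday's flask to have little substrate left to feed ring beyond that clock. Ring concentration is fraction times charge, so from Sunday's to Friday's the charge adds 0.301 to the logarithm, and the row rises on that step if the fraction loses less than that.

**The check.** My clocks give no row of their own, but the forecast gives 0.0049 M, 0.0105 M, 0.0185 M, 0.027 M and 0.035 M, a row that rises all the way, on the ground that “At higher concentrations substrate is essentially consumed”. The flasks give 0.00365 M, 0.00635 M, 0.00847 M, 0.00857 M and 0.00591 M: the row rises, then falls, since Friday's fraction loses 0.463 against Sunday's, more than the charge adds.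

    substrate + activator → activated form (k = 3.25 /M/min)
    activated form → ring (k = 4.82 /min)
    substrate + activated form → open dimer (k = 379 /M/min)
    activator + ring → over-reaction product (k = 0.210 /M/min)
    2 substrate → self-condensation product (k = 1.77 /M/min)

**Long exposure.** Friday's clock of 3.89 min is far shorter than the hour. Its substrate, the limiting reagent, stands at 0% after 0.500 h, and its ring then slips from 5.35% to 2.95%. Part of the reason is activator + ring passing into over-reaction product: without that step Friday's ends at 9.57%, and the row rises all the way. Thursday's clock, 64.8 min, outlasts the hour, and in Thursday's flask part of the reason for the low ring is substrate + activated form passing into open dimer: without that step Thursday's ends at 47.2% against 30.4%.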